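**Plan**

- Late cuts: the O–CH3 bonds at O5 and O7, the O–Si bond at O4', then C3–OH. Ring C is cut at O1–C2 and on both sides of C4 (C4–C4a, C4–C3), leading back to an ortho-iodophenol, CO and an arylacetylene that already carries ring B.
- Ring A is cut pericyclically at C8a–C4a and C5–C6 (a [2+2] pair) and at C8a–C8 (6π closure), or at the mirror-related set. This gives a 2-alkyl-3-methoxycyclobutenone and methoxyacetylene; the cyclobutenone goes back through an ynol ether and a C3 ester to (R)-α-ionone.
- Feature used: ring A is a phloroglucinol whose alkylated carbon C6 lies between the oxygenated carbons C5 and C7 and para to the ring-oxygen carbon C8a. Its precursor is therefore a 4-alkyl-3,5-dimethoxyphenol, symmetric about its C1–C4 axis, so either ortho carbon can become C4a and the 6- versus 8-alkyl question is closed before ring C exists.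
- Forward order: ionone side chain trimmed to the propanoate, ynol ether, cyclobutenone, ring A (benzannulation), iodide, ring C with ring B attached (carbonylative annulation), C3 hydroxyl, deprotection.
- Stereochemistry: the single stereocentre C1' is bought with (R)-α-ionone and no bond to it is made or broken. Its neighbouring ring double bond would migrate or cyclise onto O5/O7 under acid, so ring A carries methyl ethers that chloride can cleave and ring B a silyl ether.

Key step: step 7

Assumption: (R)-α-ionone of high enantiomeric purity and triisopropyl(4-ethynylphenoxy)silane are bought. Methyl rather than ethyl ynol ethers are used because they cannot fragment by retro-ene loss of an alkene on heating and because methyl ethers can be removed at the end by SN2 attack of chloride, without acid.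

**Step 1**
Reactants: 1 (R)-α-ionone
Product: 2 (2E)-3-[(1R)-2,6,6-trimethylcyclohex-2-en-1-yl]prop-2-enoic acid
Conditions: aq NaOCl (3.5 equiv), 1,4-dioxane, 0 °C → rt; Na2SO3; cold 1 M HCl to pH 3
Reagents that add atoms: sodium hypochlorite (aqueous) [Na+].[O-]Cl
Why: Haloform reaction, in which the acetyl methyl group is trichlorinated and the trichloromethyl ketone is cleaved by hydroxide, while at 0 °C the γ-proton at C1' should not be removed, so the stereocentre and the ring alkene are carried through unchanged.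

**Step 2**
Reactants: 2 (2E)-3-[(1R)-2,6,6-trimethylcyclohex-2-en-1-yl]prop-2-enoic acid
Product: 3 methyl (2E)-3-[(1R)-2,6,6-trimethylcyclohex-2-en-1-yl]prop-2-enoate
Conditions: MeI, K2CO3, DMF, rt
Reagents that add atoms: iodomethane CI
Why: SN2 O-alkylation of the carboxylate (esterification without acid), under conditions too mild to deconjugate the enoate.

**Step 3**
Reactants: 3 methyl (2E)-3-[(1R)-2,6,6-trimethylcyclohex-2-en-1-yl]prop-2-enoate
Product: 4 methyl 3-[(1R)-2,6,6-trimethylcyclohex-2-en-1-yl]propanoate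
Conditions: Mg turnings, MeOH, 0 °C → rt
Reagents that add atoms: none
Why: Dissolving-metal conjugate reduction (Mg in MeOH) transfers electrons only to the conjugated enoate, so the isolated trisubstituted ring alkene and C1' should stay untouched, and the methyl ester cannot be scrambled by the methoxide formed.

**Step 4**
Reactants: 4 methyl 3-[(1R)-2,6,6-trimethylcyclohex-2-en-1-yl]propanoate
Product: 6 1-methoxy-3-[(1R)-2,6,6-trimethylcyclohex-2-en-1-yl]prop-1-yne, via enol phosphate 5 (not isolated)
Conditions: LiN(i-Pr)2, THF, −78 °C; ClP(O)(OEt)2, DMPU, −78 → 0 °C; then t-BuLi (2.2 equiv), −78 °C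
Reagents that add atoms: none
Why: O-phosphorylation of the ester enolate gives the ketene acetal phosphate, from which t-BuLi removes the vinylic proton and expels diethyl phosphate (β-elimination), the established conversion of esters into 1-alkoxyalkynes, with both carbanions remote from C1'.

**Step 5**
Reactants: 6 1-methoxy-3-[(1R)-2,6,6-trimethylcyclohex-2-en-1-yl]prop-1-yne, 7 trichloroacetyl chloride
Product: 10 3-methoxy-2-{[(1R)-2,6,6-trimethylcyclohex-2-en-1-yl]methyl}cyclobut-2-en-1-one, via dichloroketene 8 (not isolated), via dichlorocyclobutenone 9 (not isolated)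
Conditions: 7 (slow addition), Zn–Cu couple, Et2O–DME, 0 °C → rt; filter; then Zn dust, AcOH–TMEDA, EtOH, 0 °C → rt
Reagents that add atoms: none
Why: Dichloroketene, released from 7 by zinc, should undergo thermal [2+2] cycloaddition with the electron-rich ynol ether far faster than with the hindered ring alkene (its carbonyl carbon bonding to the alkyl-bearing alkyne carbon), and the two α-chlorines of crude 9 are then removed by buffered zinc reduction, the standard two-stage route from alkynes to cyclobutenones.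

**Step 6**
Reactants: 11 chloroacetaldehyde dimethyl acetal
Product: 14 methoxyacetylene, via 2-chlorovinyl methyl ether 12 (not isolated), via sodium methoxyacetylide 13 (not isolated)
Conditions: NaNH2 (3 equiv), liquid NH3, −33 °C; cold saturated aq NaCl; distil into toluene at −78 °C
Reagents that add atoms: none
Why: Twofold base-induced elimination (methanol, then HCl) gives the sodium acetylide, which is protonated on quenching, the classical preparation of alkoxyacetylenes from chloroacetaldehyde acetals.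

**Step 7**
Reactants: 10 3-methoxy-2-{[(1R)-2,6,6-trimethylcyclohex-2-en-1-yl]methyl}cyclobut-2-en-1-one, 14 methoxyacetylene
Product: 19 3,5-dimethoxy-4-{[(1R)-2,6,6-trimethylcyclohex-2-en-1-yl]methyl}phenol, via vinylketene 15 (not isolated), via 4-vinylcyclobutenone 16 (not isolated), via dienylketene 17 (not isolated), via cyclohexadienone 18 (not isolated)
Conditions: 14 (3 equiv), toluene, sealed tube, 80 °C then 120 °C; then K2CO3, MeOH, rt
Reagents that add atoms: none
Why: Thermal conrotatory 4π opening of 10 gives vinylketene 15, which adds to the ynol ether in a regiospecific [2+2] cycloaddition (ketene carbonyl carbon to the alkyne CH, alkyl-bearing ketene carbon to the alkyne C–OMe) to give 16, and a second 4π opening gives dienylketene 17. Ring A is then closed by thermal disrotatory 6π electrocyclisation of 17 (ketene carbon to the terminal methylene carbon) to 18, which tautomerises to the phenol. The closest known reaction type is the Danheiser benzannulation of cyclobutenones with alkoxyacetylenes. No stereocentre is formed, since the quaternary carbon of 16 is lost on ring opening and C1' is a remote spectator under neutral thermal conditions that should neither epimerise it nor move the ring double bond. The step needs regiocontrol in the [2+2] event and chemoselectivity for the ynol ether over the ring alkene, and both follow from polarisation: the electrophilic ketene carbonyl carbon pairs with the nucleophilic β-carbon of methoxyacetylene, which the hindered trisubstituted alkene cannot match. The result is the 1,3,5-trioxygenated ring with the alkyl group para to the free hydroxyl, and the carbonate–methanol treatment frees any phenol that the ketene has acylated.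

**Step 8**
Reactants: 19 3,5-dimethoxy-4-{[(1R)-2,6,6-trimethylcyclohex-2-en-1-yl]methyl}phenol
Product: 20 2-iodo-3,5-dimethoxy-4-{[(1R)-2,6,6-trimethylcyclohex-2-en-1-yl]methyl}phenol
Conditions: N-iodosuccinimide (1.0 equiv), MeCN, −20 → 0 °C, dark
Reagents that add atoms: N-iodosuccinimide O=C1CCC(=O)N1I
Why: Electrophilic aromatic iodination of a phloroglucinol-type ring that is far more nucleophilic than the hindered ring alkene, with the para position blocked and the two ortho positions equivalent, so one equivalent should give a single mono-iodide.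

**Step 9**
Reactants: 20 2-iodo-3,5-dimethoxy-4-{[(1R)-2,6,6-trimethylcyclohex-2-en-1-yl]methyl}phenol, 21 triisopropyl(4-ethynylphenoxy)silane
Product: 24 5,7-dimethoxy-6-{[(1R)-2,6,6-trimethylcyclohex-2-en-1-yl]methyl}-2-{4-[(triisopropylsilyl)oxy]phenyl}-4H-chromen-4-one, via ynone 22 (not isolated), via enaminone 23 (not isolated)
Conditions: PdCl2(PPh3)2 (5 mol %), CO (10 atm), Et2NH, 90 °C
Reagents that add atoms: carbon monoxide [C-]#[O+]
Why: Carbonylative Sonogashira-type coupling (oxidative addition of the C–I bond to zerovalent palladium formed in situ, CO insertion, alkynylation of the acylpalladium) gives ynone 22, to which Et2NH adds to form enaminone 23, so that the phenol oxygen closes ring C by 6-endo addition–elimination at C2 instead of the 5-exo attack that would give an aurone.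

**Step 10**
Reactants: 24 5,7-dimethoxy-6-{[(1R)-2,6,6-trimethylcyclohex-2-en-1-yl]methyl}-2-{4-[(triisopropylsilyl)oxy]phenyl}-4H-chromen-4-one
Product: 27 3-hydroxy-5,7-dimethoxy-6-{[(1R)-2,6,6-trimethylcyclohex-2-en-1-yl]methyl}-2-{4-[(triisopropylsilyl)oxy]phenyl}-4H-chromen-4-one, via 3-lithioflavone 25 (not isolated), via flavon-3-ylboronate 26 (not isolated)
Conditions: LiN(i-Pr)2, THF, −78 °C; B(OMe)3, −78 → 0 °C; then 30% aq H2O2, NaHCO3, 0 °C
Reagents that add atoms: hydrogen peroxide OO
Why: C3–H lithiation of the flavone (the vinylic proton beside the carbonyl is the kinetically acidic site towards the lithium amide at −78 °C), borylation and boronate oxidation with carbon-to-oxygen migration install the 3-hydroxyl with a nucleophilic oxidant that should leave the ring alkene unepoxidised.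

**Step 11**
Reactants: 27 3-hydroxy-5,7-dimethoxy-6-{[(1R)-2,6,6-trimethylcyclohex-2-en-1-yl]methyl}-2-{4-[(triisopropylsilyl)oxy]phenyl}-4H-chromen-4-one
Product: 28 3-hydroxy-2-(4-hydroxyphenyl)-5,7-dimethoxy-6-{[(1R)-2,6,6-trimethylcyclohex-2-en-1-yl]methyl}-4H-chromen-4-one
Conditions: Bu4NF, AcOH, THF, 0 °C
Reagents that add atoms: none
Why: Fluoride-mediated cleavage of the aryl silyl ether, buffered with AcOH so that the flavonol never meets strongly basic fluoride or acid.

**Step 12**
Reactants: 28 3-hydroxy-2-(4-hydroxyphenyl)-5,7-dimethoxy-6-{[(1R)-2,6,6-trimethylcyclohex-2-en-1-yl]methyl}-4H-chromen-4-one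
Product: 29 Ugonin G
Conditions: LiCl (40 equiv), DMF, 170 °C (microwave); cold pH 5 phosphate buffer
Reagents that add atoms: none
Why: SN2 O-demethylation by chloride of the two methyl ethers that are activated by conjugation with the C4 carbonyl (C5 ortho with lithium chelation, C7 para), a neutral dealkylation known for methyl ethers of prenylated flavanones, so that the acid-labile ring alkene should neither migrate nor cyclise onto O5 or O7.

**Compound list**

1 | (R)-α-ionone, (3E)-4-[(1R)-2,6,6-trimethylcyclohex-2-en-1-yl]but-3-en-2-one | CC(=O)/C=C/[C@H]1C(C)=CCCC1(C)C | starting material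
2 | (2E)-3-[(1R)-2,6,6-trimethylcyclohex-2-en-1-yl]prop-2-enoic acid | OC(=O)/C=C/[C@H]1C(C)=CCCC1(C)C | intermediate
3 | methyl (2E)-3-[(1R)-2,6,6-trimethylcyclohex-2-en-1-yl]prop-2-enoate | COC(=O)/C=C/[C@H]1C(C)=CCCC1(C)C | intermediate
4 | methyl 3-[(1R)-2,6,6-trimethylcyclohex-2-en-1-yl]propanoate | COC(=O)CC[C@H]1C(C)=CCCC1(C)C | intermediate
5 | diethyl 1-methoxy-3-[(1R)-2,6,6-trimethylcyclohex-2-en-1-yl]prop-1-en-1-yl phosphate (E/Z) | CCOP(=O)(OCC)OC(OC)=CC[C@H]1C(C)=CCCC1(C)C | intermediate
6 | 1-methoxy-3-[(1R)-2,6,6-trimethylcyclohex-2-en-1-yl]prop-1-yne | COC#CC[C@H]1C(C)=CCCC1(C)C | intermediate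
7 | trichloroacetyl chloride | ClC(=O)C(Cl)(Cl)Cl | starting material
8 | dichloroketene | ClC(Cl)=C=O | intermediate
9 | 4,4-dichloro-3-methoxy-2-{[(1R)-2,6,6-trimethylcyclohex-2-en-1-yl]methyl}cyclobut-2-en-1-one | COC1=C(C[C@H]2C(C)=CCCC2(C)C)C(=O)C1(Cl)Cl | intermediate
10 | 3-methoxy-2-{[(1R)-2,6,6-trimethylcyclohex-2-en-1-yl]methyl}cyclobut-2-en-1-one | COC1=C(C[C@H]2C(C)=CCCC2(C)C)C(=O)C1 | intermediate
11 | chloroacetaldehyde dimethyl acetal (2-chloro-1,1-dimethoxyethane) | COC(CCl)OC | starting material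
12 | 2-chlorovinyl methyl ether (1-chloro-2-methoxyethene, E/Z) | COC=CCl | intermediate
13 | sodium methoxyacetylide | COC#[C-].[Na+] | intermediate
14 | methoxyacetylene (methoxyethyne) | COC#C | intermediate
15 | 3-methoxy-2-{[(1R)-2,6,6-trimethylcyclohex-2-en-1-yl]methyl}buta-1,3-dien-1-one | C=C(OC)C(C[C@H]1C(C)=CCCC1(C)C)=C=O | intermediate
16 | 3-methoxy-4-(1-methoxyethenyl)-4-{[(1R)-2,6,6-trimethylcyclohex-2-en-1-yl]methyl}cyclobut-2-en-1-one (both C4 epimers) | COC1=CC(=O)C1(C[C@H]2C(C)=CCCC2(C)C)C(OC)=C | intermediate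
17 | (3E)-3,5-dimethoxy-4-{[(1R)-2,6,6-trimethylcyclohex-2-en-1-yl]methyl}hexa-1,3,5-trien-1-one | O=C=C/C(OC)=C(\C(OC)=C)C[C@H]1C(C)=CCCC1(C)C | intermediate
18 | 3,5-dimethoxy-4-{[(1R)-2,6,6-trimethylcyclohex-2-en-1-yl]methyl}cyclohexa-2,4-dien-1-one | O=C1C=C(OC)C(C[C@H]2C(C)=CCCC2(C)C)=C(OC)C1 | intermediate
19 | 3,5-dimethoxy-4-{[(1R)-2,6,6-trimethylcyclohex-2-en-1-yl]methyl}phenol | COc1cc(O)cc(OC)c1C[C@H]1C(C)=CCCC1(C)C | intermediate
20 | 2-iodo-3,5-dimethoxy-4-{[(1R)-2,6,6-trimethylcyclohex-2-en-1-yl]methyl}phenol | COc1cc(O)c(I)c(OC)c1C[C@H]1C(C)=CCCC1(C)C | intermediate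
21 | triisopropyl(4-ethynylphenoxy)silane | C#Cc1ccc(O[Si](C(C)C)(C(C)C)C(C)C)cc1 | starting material
22 | 1-(6-hydroxy-2,4-dimethoxy-3-{[(1R)-2,6,6-trimethylcyclohex-2-en-1-yl]methyl}phenyl)-3-{4-[(triisopropylsilyl)oxy]phenyl}prop-2-yn-1-one | COc1cc(O)c(C(=O)C#Cc2ccc(O[Si](C(C)C)(C(C)C)C(C)C)cc2)c(OC)c1C[C@H]1C(C)=CCCC1(C)C | intermediate
23 | 3-(diethylamino)-1-(6-hydroxy-2,4-dimethoxy-3-{[(1R)-2,6,6-trimethylcyclohex-2-en-1-yl]methyl}phenyl)-3-{4-[(triisopropylsilyl)oxy]phenyl}prop-2-en-1-one (E/Z) | CCN(CC)C(=CC(=O)c1c(O)cc(OC)c(C[C@H]2C(C)=CCCC2(C)C)c1OC)c1ccc(O[Si](C(C)C)(C(C)C)C(C)C)cc1 | intermediate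
24 | 5,7-dimethoxy-6-{[(1R)-2,6,6-trimethylcyclohex-2-en-1-yl]methyl}-2-{4-[(triisopropylsilyl)oxy]phenyl}-4H-chromen-4-one | COc1cc2oc(-c3ccc(O[Si](C(C)C)(C(C)C)C(C)C)cc3)cc(=O)c2c(OC)c1C[C@H]1C(C)=CCCC1(C)C | intermediate
25 | (5,7-dimethoxy-4-oxo-6-{[(1R)-2,6,6-trimethylcyclohex-2-en-1-yl]methyl}-2-{4-[(triisopropylsilyl)oxy]phenyl}-4H-chromen-3-yl)lithium | COc1cc2oc(-c3ccc(O[Si](C(C)C)(C(C)C)C(C)C)cc3)c([Li])c(=O)c2c(OC)c1C[C@H]1C(C)=CCCC1(C)C | intermediate
26 | dimethyl (5,7-dimethoxy-4-oxo-6-{[(1R)-2,6,6-trimethylcyclohex-2-en-1-yl]methyl}-2-{4-[(triisopropylsilyl)oxy]phenyl}-4H-chromen-3-yl)boronate | COB(OC)c1c(-c2ccc(O[Si](C(C)C)(C(C)C)C(C)C)cc2)oc2cc(OC)c(C[C@H]3C(C)=CCCC3(C)C)c(OC)c2c1=O | intermediate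
27 | 3-hydroxy-5,7-dimethoxy-6-{[(1R)-2,6,6-trimethylcyclohex-2-en-1-yl]methyl}-2-{4-[(triisopropylsilyl)oxy]phenyl}-4H-chromen-4-one | COc1cc2oc(-c3ccc(O[Si](C(C)C)(C(C)C)C(C)C)cc3)c(O)c(=O)c2c(OC)c1C[C@H]1C(C)=CCCC1(C)C | intermediate
28 | 3-hydroxy-2-(4-hydroxyphenyl)-5,7-dimethoxy-6-{[(1R)-2,6,6-trimethylcyclohex-2-en-1-yl]methyl}-4H-chromen-4-one | COc1cc2oc(-c3ccc(O)cc3)c(O)c(=O)c2c(OC)c1C[C@H]1C(C)=CCCC1(C)C | intermediate
29 | Ugonin G, 3,5,7-trihydroxy-2-(4-hydroxyphenyl)-6-{[(1R)-2,6,6-trimethylcyclohex-2-en-1-yl]methyl}-4H-chromen-4-one | CC1=CCCC(C)(C)[C@H]1Cc1c(O)cc2oc(-c3ccc(O)cc3)c(O)c(=O)c2c1O | target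

**Step count and risks**

Total step count: 12. Longest linear sequence: 11 steps (1 to 29 through steps 1–5 and 7–12; step 6 is a one-step side branch).

Steps most likely to fail:

1. Step 12. The chloride-induced dealkylation may stop after one ether (the C7 ether reacts more slowly once the first phenoxide is present), or the flavonol may degrade in hot DMF. Fallback: a two-stage dealkylation that sets out from 28. MgI2·OEt2 in THF at 60 °C cleaves the peri ether alone, by chelation between the C4 carbonyl and O5 with iodide attacking the methyl group under aprotic conditions. This gives 3,5-dihydroxy-2-(4-hydroxyphenyl)-7-methoxy-6-{[(1R)-2,6,6-trimethylcyclohex-2-en-1-yl]methyl}-4H-chromen-4-one F1. The remaining C7 methyl ether is then removed with PhSH and catalytic K2CO3 in NMP at 150 °C (thiolate SN2, each phenoxide being reprotonated by the thiol), which returns to the route at 29.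

2. Step 7. Electrocyclic opening of the vinylogous-ester cyclobutenone may be slow, so that the vinylketene dimerises or acylates the product phenol faster than the ynol ether traps it. Fallback: the same vinylketene 15 is generated at room temperature by a photochemical Wolff rearrangement, setting out from ester 4.
   - MeNH(OMe)·HCl and i-PrMgCl in THF give the Weinreb amide N-methoxy-N-methyl-3-[(1R)-2,6,6-trimethylcyclohex-2-en-1-yl]propanamide F2.
   - 1-Methoxyvinyllithium (methyl vinyl ether, t-BuLi, THF) converts it into 2-methoxy-5-[(1R)-2,6,6-trimethylcyclohex-2-en-1-yl]pent-1-en-3-one F3.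
   - Detrifluoroacetylative diazo transfer starts with LiN(SiMe3)2 and CF3CO2CH2CF3, giving 1,1,1-trifluoro-5-methoxy-3-{[(1R)-2,6,6-trimethylcyclohex-2-en-1-yl]methyl}hex-5-ene-2,4-dione F4.
   - MsN3 and Et3N in aqueous MeCN then give 4-diazo-2-methoxy-5-[(1R)-2,6,6-trimethylcyclohex-2-en-1-yl]pent-1-en-3-one F5.
   - Irradiation of F5 at 300 nm with 14 in CH2Cl2, followed by warming to 80 °C, gives 15 (migration of the methoxyvinyl group) and from it, through 16 to 18, phenol 19, where the route is rejoined.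

3. Step 9. CO insertion at the hindered, electron-rich arylpalladium bond may lag behind direct alkynylation, which would end in a 2-arylbenzofuran, or ring closure may go 5-exo to the aurone. Fallback: the ynone is built without palladium, setting out from phenol 19 (iodide 20 is bypassed).
   - Magnesium-phenoxide-directed ortho-formylation (MgCl2, Et3N, paraformaldehyde, MeCN, reflux; Casnati–Skattebøl conditions) gives 6-hydroxy-2,4-dimethoxy-3-{[(1R)-2,6,6-trimethylcyclohex-2-en-1-yl]methyl}benzaldehyde F6.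
   - Two equivalents of the lithium acetylide of 21 (n-BuLi, THF, −78 °C) give 1-(6-hydroxy-2,4-dimethoxy-3-{[(1R)-2,6,6-trimethylcyclohex-2-en-1-yl]methyl}phenyl)-3-{4-[(triisopropylsilyl)oxy]phenyl}prop-2-yn-1-ol F7.
   - MnO2 in CH2Cl2 oxidises F7 to ynone 22, which with Et2NH in EtOH closes through 23 to flavone 24, where the route is rejoined.

**Further compounds**

F1 | step 12 | 3,5-dihydroxy-2-(4-hydroxyphenyl)-7-methoxy-6-{[(1R)-2,6,6-trimethylcyclohex-2-en-1-yl]methyl}-4H-chromen-4-one | COc1cc2oc(-c3ccc(O)cc3)c(O)c(=O)c2c(O)c1C[C@H]1C(C)=CCCC1(C)C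
F2 | step 7 | N-methoxy-N-methyl-3-[(1R)-2,6,6-trimethylcyclohex-2-en-1-yl]propanamide | CON(C)C(=O)CC[C@H]1C(C)=CCCC1(C)C
F3 | step 7 | 2-methoxy-5-[(1R)-2,6,6-trimethylcyclohex-2-en-1-yl]pent-1-en-3-one | C=C(OC)C(=O)CC[C@H]1C(C)=CCCC1(C)C
F4 | step 7 | 1,1,1-trifluoro-5-methoxy-3-{[(1R)-2,6,6-trimethylcyclohex-2-en-1-yl]methyl}hex-5-ene-2,4-dione (C3 epimers) | C=C(OC)C(=O)C(C[C@H]1C(C)=CCCC1(C)C)C(=O)C(F)(F)F
F5 | step 7 | 4-diazo-2-methoxy-5-[(1R)-2,6,6-trimethylcyclohex-2-en-1-yl]pent-1-en-3-one | C=C(OC)C(=O)C(=[N+]=[N-])C[C@H]1C(C)=CCCC1(C)C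
F6 | step 9 | 6-hydroxy-2,4-dimethoxy-3-{[(1R)-2,6,6-trimethylcyclohex-2-en-1-yl]methyl}benzaldehyde | COc1cc(O)c(C=O)c(OC)c1C[C@H]1C(C)=CCCC1(C)C
F7 | step 9 | 1-(6-hydroxy-2,4-dimethoxy-3-{[(1R)-2,6,6-trimethylcyclohex-2-en-1-yl]methyl}phenyl)-3-{4-[(triisopropylsilyl)oxy]phenyl}prop-2-yn-1-ol (both carbinol epimers) | COc1cc(O)c(C(O)C#Cc2ccc(O[Si](C(C)C)(C(C)C)C(C)C)cc2)c(OC)c1C[C@H]1C(C)=CCCC1(C)C
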